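The two oxiranes are disconnected last and together: epoxytwinol A is traced to the C2-symmetric cage bis(quinone monoketal) 17, in which rings A (C5, C6, C7, C9, C11, C12) and B (C16, C17, C18, C20, C22, C23) are 4,4-dimethoxycyclohexadienones. One Weitz–Scheffer operation exploits the fact that each ring holds a single disubstituted enone bond (C9=C11, C20=C22) beside a tetrasubstituted, cage-bound one: bulky Ph3COO− adds to C9 and C22, closes on C11 and C20 and sets four stereocentres on the convex ring faces. The cage comes from a C2-symmetric diaryl hexanediol and a glyoxal acetal by double oxa-Pictet–Spengler closure.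

Key step: step 12

Assumption: atom labels follow the target SMILES read left to right; "outer face" of ring A (ring B) is the face on the side of the ring's own O3–C2 (O26–C27) bridge and its exo methyl, turned away from the other half of the cage, and compounds 1, 3, 6, 13 and Ph3COOH are taken as purchasable.

Step 1
Reactants: 1 3-bromo-4-methoxyphenol
Product: 2 4-(benzyloxy)-2-bromo-1-methoxybenzene
Conditions: BnBr, K2CO3, DMF, rt
Reagents that add atoms: benzyl bromide, BrCc1ccccc1
Why: Williamson ether synthesis, in which the phenoxide is the only nucleophile and the benzyl ether formed survives every step up to the hydrogenolysis in step 10.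

Step 2
Reactants: 2 4-(benzyloxy)-2-bromo-1-methoxybenzene; 3 (2-tert-butoxy-2-oxoethyl)zinc bromide
Product: 4 tert-butyl [5-(benzyloxy)-2-methoxyphenyl]acetate
Conditions: Pd(dba)2 (2 mol %), P(t-Bu)3 (2 mol %), THF, rt
Reagents that add atoms: none
Why: Palladium-catalysed α-arylation of a zinc ester enolate (Reformatsky reagent in a Negishi-type coupling), in which oxidative addition of the aryl bromide to zerovalent palladium, transmetalation and reductive elimination run under neutral conditions, so diarylation and ester condensation are not expected.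

Step 3
Reactants: 4 tert-butyl [5-(benzyloxy)-2-methoxyphenyl]acetate
Product: 5 [5-(benzyloxy)-2-methoxyphenyl]acetic acid
Conditions: CF3CO2H, CH2Cl2, 0 °C to rt
Reagents that add atoms: none
Why: Acidolysis of the tert-butyl ester (E1 loss of 2-methylpropene) frees the acid, while the aryl benzyl and methyl ethers tolerate short exposure to the acid at room temperature.

Step 4
Reactants: 5 [5-(benzyloxy)-2-methoxyphenyl]acetic acid; 6 (S)-4-benzyloxazolidin-2-one
Product: 8 (S)-4-benzyl-3-{[5-(benzyloxy)-2-methoxyphenyl]acetyl}oxazolidin-2-one, via mixed pivalic anhydride 7 (not isolated)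
Conditions: t-BuCOCl, Et3N, THF, −20 °C; then 6, LiCl, −20 °C to rt
Reagents that add atoms: pivaloyl chloride, CC(C)(C)C(Cl)=O (its atoms remain only in intermediate 7)
Why: N-Acylation of the oxazolidinone auxiliary through a mixed anhydride, in which the LiCl-activated carbamate attacks the less hindered arylacetyl carbonyl and no stereocentre is created.

Step 5
Reactants: 8 (S)-4-benzyl-3-{[5-(benzyloxy)-2-methoxyphenyl]acetyl}oxazolidin-2-one (two molecules)
Product: 9 (2S,3S)-2,3-bis[5-(benzyloxy)-2-methoxyphenyl]-1,4-bis[(S)-4-benzyl-2-oxooxazolidin-3-yl]butane-1,4-dione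
Conditions: LiN(i-Pr)2, THF, −78 °C; then TiCl4, −78 °C to rt
Reagents that add atoms: none
Why: Oxidative enolate homocoupling, a reaction known for 3-(arylacetyl)oxazolidin-2-ones: the chelated Z-enolate is passed to tetravalent titanium, one-electron transfer gives trivalent titanium and an α-acyl radical, and C–C coupling on the face opposite the 4-benzyl group at both carbons should give the chiral 2S,3S pair instead of the meso isomer.

Step 6
Reactants: 9 (2S,3S)-bis(imide)
Product: 10 S,S'-diethyl (2S,3S)-2,3-bis[5-(benzyloxy)-2-methoxyphenyl]butanebis(thioate)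
Conditions: EtSH, n-BuLi, THF, 0 °C
Reagents that add atoms: ethanethiol, CCS
Why: Thiolate acyl transfer on the imide, in which the soft and weakly basic LiSEt attacks the exocyclic carbonyl even of hindered imides and releases the auxiliary without enolising the benzylic carbons, so both stay S.

Step 7
Reactants: 10 (2S,3S)-bis(thioester)
Product: 11 (3S,4S)-3,4-bis[5-(benzyloxy)-2-methoxyphenyl]hexane-2,5-dione
Conditions: MeZnCl, PdCl2(PPh3)2 (10 mol %), THF–toluene, rt
Reagents that add atoms: methylzinc chloride, C[Zn]Cl
Why: Fukuyama coupling, in which zerovalent palladium inserts into each C(O)–S bond, the methylzinc reagent transmetalates and reductive elimination gives the methyl ketone under non-basic conditions that should not epimerise the acidic benzylic centres.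

Step 8
Reactants: 11 (3S,4S)-diketone
Product: 12 (2R,3S,4S,5R)-3,4-bis[5-(benzyloxy)-2-methoxyphenyl]hexane-2,5-diol
Conditions: (S)-1-methyl-3,3-diphenyltetrahydro-1H,3H-pyrrolo[1,2-c][1,3,2]oxazaborole (40 mol %), BH3·SMe2, THF, −20 °C; then MeOH
Reagents that add atoms: none
Why: Corey–Bakshi–Shibata reduction, in which the (S)-oxazaborolidine–borane complex places the branched substituent of each methyl ketone away from the catalyst and delivers hydride to give the 2R and 5R carbinols, the sense also favoured by Felkin–Anh attack anti to the aryl group, so each half becomes 2,3-syn.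

Step 9
Reactants: 12 (2R,3S,4S,5R)-diol; 13 1,1,2,2-tetramethoxyethane
Product: 15 cage bis(benzyl ether), via mono-isochroman acetal 14 (not isolated)
Conditions: 13 (1.05 equiv, slow addition), BF3·OEt2, CH2Cl2 (0.01 M), −20 °C to rt
Reagents that add atoms: none
Why: Twofold oxa-Pictet–Spengler cyclisation, the reaction type used on 1-(2,5-dialkoxyphenyl)propan-2-ols: O3 and then O26 exchange into the acetal, each oxocarbenium ion is attacked by the only free ortho carbon of its arene (C5, C17), the bridged cage allows one configuration at C4 and C25 (S,S), C4 of 14 can still equilibrate through its enol ether before the second closure, and the methyl groups end exo because C2 and C27 are already fixed.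

Step 10
Reactants: 15 cage bis(benzyl ether)
Product: 16 cage bis(phenol)
Conditions: H2 (1 atm), Pd/C, EtOAc, rt
Reagents that add atoms: none
Why: Hydrogenolysis cleaves the two aryl benzyl ethers as toluene much faster than the ring-bound, hindered C4–O3 and C25–O26 benzylic ether bonds and touches no stereocentre.

Step 11
Reactants: 16 cage bis(phenol)
Product: 17 cage bis(quinone monoketal)
Conditions: PhI(OAc)2, MeOH, 0 °C
Reagents that add atoms: methanol, CO
Why: Oxidative dearomatisation of a p-methoxyphenol with the trivalent iodine reagent, in which methanol attacks the methoxy-bearing para carbon (C7, C23) and the carbonyl appears at the former phenol carbon (C12, C18), which fixes the ketone and ketal positions needed later.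

Step 12
Reactants: 17 cage bis(quinone monoketal)
Product: 18 cage bis(epoxy monoketal)
Conditions: Ph3COOH (3 equiv), NaN(SiMe3)2 (2.6 equiv), toluene–THF, −78 to −40 °C
Reagents that add atoms: triphenylmethyl hydroperoxide, OOC(c1ccccc1)(c1ccccc1)c1ccccc1
Why: Ph3COONa adds in conjugate fashion to the only unsubstituted β-carbon of each cross-conjugated dienone, C9 in ring A and C22 in ring B (β to the C12 and C18 carbonyls and next to the ketal carbons), and the enolate so formed attacks the proximal peroxide oxygen through C11 (C20), expelling triphenylmethoxide. This is the Weitz–Scheffer nucleophilic epoxidation, well established for 4,4-dimethoxycyclohexa-2,5-dienones. Each oxirane closes by 3-exo-tet displacement at oxygen, so the ring fusion is necessarily cis and C11 (C20) must take the configuration that C9 (C22) received. C9 and C22 in turn are set by the cage: the inner face of ring A lies over the O26–C27 bridge of the other half (ring B over O3–C2), while the outer face is flanked only by the ring's own bridge, which tilts away with its methyl group exo, so the bulky trityl peroxide should enter from the outer face, the one the target requires. The step needs site selectivity between the two enone bonds of each ring, secured because C6 and C17 are fully substituted and cage-bound, and it needs the ketone to act only as a 1,4-acceptor, secured by the ketals at C7 and C23 and by keeping the amide base below the amount of hydroperoxide. Because the C2 axis makes the two rings equivalent, a single facial preference delivers all four new stereocentres (C9, C11, C20, C22).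

Step 13
Reactants: 18 cage bis(epoxy monoketal)
Product: 19 cage bis(epoxy alcohol) bis(dimethyl ketal)
Conditions: NaBH4, CeCl3·7H2O, MeOH, −78 °C
Reagents that add atoms: none
Why: Luche reduction, in which CeCl3 makes the borohydride a hard 1,2-donor and bridges each carbonyl (C12, C18) to the neighbouring oxirane oxygen, so hydride should arrive on the outer, epoxide-bearing face as documented for cyclic α,β-epoxy ketones, placing each hydroxyl anti to its oxirane on the inner face, which is itself screened by the bridge beneath.

Step 14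
Reactants: 19 cage bis(epoxy alcohol) bis(dimethyl ketal)
Product: 20 epoxytwinol A
Conditions: aq. HF, MeCN, 0 °C
Reagents that add atoms: water, O
Why: Acid-catalysed ketal hydrolysis through the C7 (C23) oxocarbenium ion, allylic to C5=C6 (C16=C17), unveils both enones under conditions commonly used for epoxyquinol monoketals and mild enough for the oxiranes, the allylic alcohols and the cage ethers, with no stereocentre touched.

Compound list
1 | 3-bromo-4-methoxyphenol | COc1ccc(O)cc1Br | starting material
2 | 4-(benzyloxy)-2-bromo-1-methoxybenzene | COc1ccc(OCc2ccccc2)cc1Br | intermediate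
3 | (2-tert-butoxy-2-oxoethyl)zinc bromide (Reformatsky reagent, ether solution) | CC(C)(C)OC(=O)C[Zn]Br | starting material
4 | tert-butyl [5-(benzyloxy)-2-methoxyphenyl]acetate | COc1ccc(OCc2ccccc2)cc1CC(=O)OC(C)(C)C | intermediate
5 | [5-(benzyloxy)-2-methoxyphenyl]acetic acid | COc1ccc(OCc2ccccc2)cc1CC(O)=O | intermediate
6 | (S)-4-benzyloxazolidin-2-one | O=C1N[C@@H](Cc2ccccc2)CO1 | starting material
7 | [5-(benzyloxy)-2-methoxyphenyl]acetic pivalic anhydride | COc1ccc(OCc2ccccc2)cc1CC(=O)OC(=O)C(C)(C)C | intermediate
8 | (S)-4-benzyl-3-{[5-(benzyloxy)-2-methoxyphenyl]acetyl}oxazolidin-2-one | COc1ccc(OCc2ccccc2)cc1CC(=O)N1[C@@H](Cc2ccccc2)COC1=O | intermediate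
9 | (2S,3S)-2,3-bis[5-(benzyloxy)-2-methoxyphenyl]-1,4-bis[(S)-4-benzyl-2-oxooxazolidin-3-yl]butane-1,4-dione | O=C([C@H](c1cc(OCc2ccccc2)ccc1OC)[C@@H](c1cc(OCc2ccccc2)ccc1OC)C(=O)N1[C@@H](Cc2ccccc2)COC1=O)N1[C@@H](Cc2ccccc2)COC1=O | intermediate
10 | S,S'-diethyl (2S,3S)-2,3-bis[5-(benzyloxy)-2-methoxyphenyl]butanebis(thioate) | CCSC(=O)[C@H](c1cc(OCc2ccccc2)ccc1OC)[C@@H](c1cc(OCc2ccccc2)ccc1OC)C(=O)SCC | intermediate
11 | (3S,4S)-3,4-bis[5-(benzyloxy)-2-methoxyphenyl]hexane-2,5-dione | CC(=O)[C@H](c1cc(OCc2ccccc2)ccc1OC)[C@@H](c1cc(OCc2ccccc2)ccc1OC)C(C)=O | intermediate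
12 | (2R,3S,4S,5R)-3,4-bis[5-(benzyloxy)-2-methoxyphenyl]hexane-2,5-diol | C[C@@H](O)[C@H](c1cc(OCc2ccccc2)ccc1OC)[C@@H](c1cc(OCc2ccccc2)ccc1OC)[C@@H](C)O | intermediate
13 | 1,1,2,2-tetramethoxyethane (glyoxal bis(dimethyl acetal)) | COC(OC)C(OC)OC | starting material
14 | (1S,3R,4S)-8-(benzyloxy)-1-(dimethoxymethyl)-5-methoxy-3-methylisochroman bearing at C4 the (1S,2R)-1-[5-(benzyloxy)-2-methoxyphenyl]-2-hydroxypropyl group | C[C@H]1O[C@H](C(OC)OC)c2c(OCc3ccccc3)ccc(OC)c2[C@@H]1[C@@H](c1cc(OCc2ccccc2)ccc1OC)[C@@H](C)O | intermediate
15 | cage bis(benzyl ether): target skeleton (2R,4S,14S,15S,25S,27R) with rings A and B aromatic, OMe on C7 and C23, OBn on C12 and C18, methyls C1 and C28 exo | C[C@H]1O[C@H]2c3c(c(OC)ccc3OCc3ccccc3)[C@@H]1[C@H]1c3c(c(OCc4ccccc4)ccc3OC)[C@@H]2O[C@@H]1C | intermediate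
16 | cage bis(phenol): as 15 with free OH on C12 and C18 | C[C@H]1O[C@H]2c3c(c(OC)ccc3O)[C@@H]1[C@H]1c3c(c(O)ccc3OC)[C@@H]2O[C@@H]1C | intermediate
17 | cage bis(quinone monoketal): ketones at C12 and C18, dimethyl ketals at C7 and C23, disubstituted C9=C11 and C20=C22 | C[C@H]1O[C@H]2C3=C(C(OC)(OC)C=CC3=O)[C@@H]1[C@H]1C3=C(C(=O)C=CC3(OC)OC)[C@@H]2O[C@@H]1C | intermediate
18 | cage bis(epoxy monoketal): cis-oxiranes C9–O10–C11 and C20–O21–C22 on the outer faces, ketones at C12 and C18, ketals at C7 and C23 | C[C@H]1O[C@H]2C3=C(C(OC)(OC)[C@@H]4O[C@@H]4C3=O)[C@@H]1[C@H]1C3=C(C(=O)[C@H]4O[C@H]4C3(OC)OC)[C@@H]2O[C@@H]1C | intermediate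
19 | cage bis(epoxy alcohol) bis(dimethyl ketal): (12S,18S)-hydroxyls on the inner faces, anti to the oxiranes | C[C@H]1O[C@H]2C3=C(C(OC)(OC)[C@@H]4O[C@@H]4[C@H]3O)[C@@H]1[C@H]1C3=C([C@H](O)[C@H]4O[C@H]4C3(OC)OC)[C@@H]2O[C@@H]1C | intermediate
20 | epoxytwinol A, (2R,4S,9R,11R,12S,14S,15S,18S,20R,22R,25S,27R) in the labels of the target SMILES | C[C@H]1O[C@H]2C3=C(C(=O)[C@@H]4O[C@@H]4[C@H]3O)[C@@H]1[C@H]1C3=C([C@H](O)[C@H]4O[C@H]4C3=O)[C@@H]2O[C@@H]1C | target

Total step count: 14. Longest linear sequence: 14 steps (1 to 20).

Steps most likely to fail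

1. Step 12. The peroxide may add with poor or inverted facial selectivity if the cleft face competes, and over-oxidation may set in on long reaction times. The fallback replaces cage control by auxiliary control, a known tactic for quinone monoketals. Setting out from 17, acid-catalysed exchange of both dimethyl ketals with (2S,4S)-pentane-2,4-diol (pyridinium p-toluenesulfonate, benzene, reflux) should give the bis(spiro-1,3-dioxane) dienone F1, whose axial ring methyl screens one face of C9 and C22. The diol enantiomer is to be chosen so that the screened face is the cleft face; both enantiomers are sold. The same Ph3COOH/NaN(SiMe3)2 epoxidation should then give the bis(epoxide) F2, and Luche reduction the bis(epoxy alcohol) F3. Aqueous HF in MeCN removes the dioxanes and the route is rejoined at 20.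

2. Step 9. The second, transannular ring closure may lose to oligomerisation, to a 1,2-hydride shift of the C25 oxocarbenium ion, or to trapping of the wrong C4 epimer. The fallback makes the C4–C25 bond by carbonyl coupling. Setting out from 12, CH2(OMe)2 and BF3·OEt2 close two independent isochromans to the 4,4'-linked bis(isochroman) F4. DDQ in wet CH2Cl2 oxidises both benzylic O–CH2 groups to the bis(lactol) F5. SmI2 in THF couples the two ring-opened aryl aldehydes in a pinacol reaction to the eight-membered diol F6. Camphor-10-sulfonic acid in CH2Cl2 then ionises the benzylic carbinols, O3 and O26 close the two pyran rings, and the route is rejoined at 15.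

3. Step 13. Hydride may enter from the cleft face and give the syn epoxy alcohols, or add in 1,4 fashion.

Further compounds
F1 | step 12 | cage bis(quinone monoketal) with (4S,6S)-4,6-dimethyl-1,3-dioxane spiroketals at C7 and C23 | C[C@H]1O[C@H]2C3=C(C4(O[C@@H](C)C[C@H](C)O4)C=CC3=O)[C@@H]1[C@H]1C3=C(C(=O)C=CC34O[C@@H](C)C[C@H](C)O4)[C@@H]2O[C@@H]1C
F2 | step 12 | outer-face bis(epoxide) of F1 | C[C@H]1O[C@H]2C3=C(C4(O[C@@H](C)C[C@H](C)O4)[C@@H]4O[C@@H]4C3=O)[C@@H]1[C@H]1C3=C(C(=O)[C@H]4O[C@H]4C34O[C@@H](C)C[C@H](C)O4)[C@@H]2O[C@@H]1C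
F3 | step 12 | bis(epoxy alcohol) bis(dioxane ketal), hydroxyls anti to the oxiranes | C[C@H]1O[C@H]2C3=C(C4(O[C@@H](C)C[C@H](C)O4)[C@@H]4O[C@@H]4[C@H]3O)[C@@H]1[C@H]1C3=C([C@H](O)[C@H]4O[C@H]4C34O[C@@H](C)C[C@H](C)O4)[C@@H]2O[C@@H]1C
F4 | step 9 | 4,4'-linked bis(isochroman), C4 and C25 as CH2 | C[C@H]1OCc2c(OCc3ccccc3)ccc(OC)c2[C@@H]1[C@H]1c2c(OC)ccc(OCc3ccccc3)c2CO[C@@H]1C
F5 | step 9 | bis(lactol), C4 and C25 as CH(OH), anomers not defined | C[C@H]1OC(O)c2c(OCc3ccccc3)ccc(OC)c2[C@@H]1[C@H]1c2c(OC)ccc(OCc3ccccc3)c2C(O)O[C@@H]1C
F6 | step 9 | eight-membered pinacol diol with two free 1-hydroxyethyl arms, C4/C25 carbinol configuration not defined | C[C@@H](O)[C@@H]1c2c(OC)ccc(OCc3ccccc3)c2C(O)C(O)c2c(OCc3ccccc3)ccc(OC)c2[C@H]1[C@@H](C)O
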